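**Plan**
1. Retrosynthetic cuts: first the three O–Si bonds and C5–Cl. Next C1'=C2', which releases a C2'–C7' allylic phosphonate. Then the C3=C4 and C4a=C5 π bonds, the C7–CH3 bond and the oxidation level of C1. Last, C4a–C5 and C8–C8a together in one [4+2] step.
2. Enabling feature (isochromene numbering O2, C1, C3, C4, C4a, C5–C8, C8a; side chain primed): ring A is a six-membered carbocycle oxygenated at C6, C7 and C8, and its C8–O bond is cis to the C8a–C1 bond. With C1 drawn as a lactone carbonyl, C4a=C8a is the alkene of a dihydropyranone (ring B) and C5–C8 is a 1,2,3-trioxygenated butadiene. An endo addition then gives this cis relation directly.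
3. Forward order: ring B by ring-closing metathesis, then ring A by the cycloaddition. Ring B is reduced open and re-closed as the cyclic ether while C6 stays masked as its enol silane. C7 methylation, twofold dehydrogenation, chain attachment, chlorination and desilylation follow.
4. Stereochemistry: C3 comes from (R)-benzyl glycidyl ether, steers C4a/C8a by anti approach and is erased later. C8 follows from the endo rule and C7 from convex-face methylation anti to O8. C5'/C6' come from ethyl (S)-3-hydroxybutanoate by anti-selective Fráter–Seebach methylation. Both E alkenes come from stabilised-ylide and phosphonate olefinations.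

Key step: step 6

Abbreviations: Bn = benzyl, TBS = tert-butyldimethylsilyl, TES = triethylsilyl, Ts = p-toluenesulfonyl.
Assumption: the geometry of the aldehyde-derived enol silane made in step 12 is not controlled. Both isomers converge in step 13, so that double bond carries no descriptor in its SMILES.

**Step 1**
Reactants: 1 (R)-benzyl glycidyl ether
Product: 2 (R)-1-(benzyloxy)pent-4-en-2-ol
Conditions: CH2=CHMgBr (1.5 equiv), CuI (10 mol %), THF, −40 to −20 °C
Reagents that add atoms: vinylmagnesium bromide, C=C[Mg]Br
Why: Copper-catalysed Grignard opening of a terminal epoxide is an SN2 attack at the unsubstituted carbon, so the carbinol centre (future C3, R) is carried over unchanged.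

**Step 2**
Reactants: 2 (R)-1-(benzyloxy)pent-4-en-2-ol; 3 acryloyl chloride
Product: 4 (R)-1-(benzyloxy)pent-4-en-2-yl acrylate
Conditions: Et3N, DMAP (cat.), CH2Cl2, 0 °C
Reagents that add atoms: none
Why: Routine O-acylation of a secondary alcohol by an acid chloride installs C1 and C8a without touching the stereocentre.

**Step 3**
Reactants: 4 (R)-1-(benzyloxy)pent-4-en-2-yl acrylate
Product: 5 (R)-6-(benzyloxymethyl)-5,6-dihydro-2H-pyran-2-one
Conditions: second-generation Grubbs catalyst (H2IMes)(PCy3)Cl2Ru=CHPh (5 mol %), CH2Cl2 (0.01 M), 40 °C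
Reagents that add atoms: none
Why: Ring-closing metathesis of an acrylate with a terminal alkene is the standard entry to 6-substituted 5,6-dihydropyran-2-ones and closes ring B with loss of ethene, the electron-poor acrylate being handled well by the N-heterocyclic-carbene ruthenium catalyst.

**Step 4**
Reactants: 6 1-(benzyloxy)propan-2-one
Product: 8 (Z)-3-(benzyloxy)-4-(tert-butyldimethylsilyloxy)but-3-en-2-one, via sodium enolate 7 (not isolated)
Conditions: NaH (1.1 equiv), HCO2Et (3 equiv), EtOH (cat.), THF, 0 °C to rt; then TBSCl (1.1 equiv), 0 °C to rt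
Reagents that add atoms: ethyl formate, CCOC=O; tert-butyldimethylsilyl chloride, CC(C)(C)[Si](C)(C)Cl; sodium hydride, [H-].[Na+] (supplies the sodium of 7 only)
Why: Crossed Claisen formylation under equilibrating conditions ends at the more acidic, oxygen-flanked CH2 (future C7), the hard silyl chloride traps the resulting enolate on oxygen, the isomer having O8 trans to the acetyl group (the two C–O bonds cis) is the less crowded one, and silylation on the other oxygen would converge on the same diene in step 5.

**Step 5**
Reactants: 8 (Z)-3-(benzyloxy)-4-(tert-butyldimethylsilyloxy)but-3-en-2-one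
Product: 9 (1Z)-2-(benzyloxy)-1,3-bis(tert-butyldimethylsilyloxy)buta-1,3-diene (O on C1 trans to C3)
Conditions: TBSOTf (1.1 equiv), Et3N (2 equiv), Et2O, 0 °C
Reagents that add atoms: tert-butyldimethylsilyl triflate, CC(C)(C)[Si](C)(C)OS(=O)(=O)C(F)(F)F
Why: Soft enolisation of a methyl ketone by a silyl triflate and a tertiary amine is the usual way to 3-silyloxybutadienes and leaves the geometry of the existing enol ether untouched.

**Step 6**
Reactants: 5 (R)-6-(benzyloxymethyl)-5,6-dihydro-2H-pyran-2-one; 9 (1Z)-2-(benzyloxy)-1,3-bis(tert-butyldimethylsilyloxy)buta-1,3-diene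
Product: 10 (3R,4aR,8R,8aR)-7-(benzyloxy)-3-(benzyloxymethyl)-6,8-bis(tert-butyldimethylsilyloxy)-3,4,4a,5,8,8a-hexahydro-1H-isochromen-1-one (cis-fused; H4a, H8a and the C3 substituent on one face, O8 on the other)
Conditions: 9 (2 equiv), 2,6-di-tert-butyl-4-methylphenol (trace), CH2Cl2, 13 kbar, 40 °C, 72 h
Reagents that add atoms: none
Why: This is a concerted, asynchronous normal-electron-demand [4+2] cycloaddition in which three oxygen donors raise the HOMO of 9 and high pressure exploits the negative activation volume, so that the weakly activated lactone can react without a Lewis acid that might strip the silyl groups. The closest known reaction type is the Diels–Alder addition of 1-alkoxy-3-silyloxybutadienes to α,β-unsaturated δ-lactones. Ring A closes in the cycloaddition itself as a six-membered annulation on the C4a=C8a edge of ring B, and because C4a–C5 and C8–C8a form suprafacially the ring fusion is cis. The required regiochemistry follows from C5 being pushed by the C6 oxygen and, vinylogously, by the C8 oxygen while C8 is pushed only by the C7 oxygen, so the CH2 terminus bonds to the electrophilic β-carbon C4a. C4a and C8a are set by approach of the diene anti to the pseudoequatorial C3 benzyloxymethyl group of the half-chair lactone (the face preference known from trans-selective conjugate additions to 6-substituted dihydropyranones), and C8 is set by the endo transition state, which places the outward-pointing C8 silyloxy group cis to the C1 carbonyl. Only the diene isomer with O8 trans to C6 can reach the s-cis conformation, so a minor geometric isomer should stay behind and not leak into the stereochemical outcome.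

**Step 7**
Reactants: 10 cycloadduct lactone
Product: 11 (2R)-1-(benzyloxy)-3-[(1R,5R,6S)-4-(benzyloxy)-3,5-bis(tert-butyldimethylsilyloxy)-6-(hydroxymethyl)cyclohex-3-en-1-yl]propan-2-ol (ring B opened: C1H2OH and C3HOH)
Conditions: i-Bu2AlH (4.5 equiv), CH2Cl2, −78 to 0 °C
Reagents that add atoms: none
Why: Exhaustive hydride reduction of a lactone gives the 1,5-diol, the C6 ketone being protected as its enol silane and the covalent aluminium alkoxides formed being too weakly nucleophilic to pull the silyl group from O8 over to the C1 oxygen.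

**Step 8**
Reactants: 11 diol
Product: 13 (3R,4aR,8R,8aS)-7-(benzyloxy)-3-(benzyloxymethyl)-6,8-bis(tert-butyldimethylsilyloxy)-3,4,4a,5,8,8a-hexahydro-1H-isochromene, via primary tosylate 12 (not isolated)
Conditions: TsCl (1.05 equiv), Et3N, DMAP (cat.), CH2Cl2, 0 °C; solvent switch; NaH (1.5 equiv), THF, 0 to 40 °C
Reagents that add atoms: p-toluenesulfonyl chloride, Cc1ccc(cc1)S(=O)(=O)Cl (its atoms remain in 12 only)
Why: Selective sulfonylation of the primary C1 hydroxyl followed by an intramolecular Williamson etherification (6-exo-tet attack of the C3 alkoxide on C1) re-forms ring B at the ether oxidation level under non-acidic conditions that the enol silane tolerates, and no bond to a stereocentre is broken.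

**Step 9**
Reactants: 13 bicyclic enol silane
Product: 14 (3R,4aR,7R,8R,8aS)-7-(benzyloxy)-3-(benzyloxymethyl)-8-(tert-butyldimethylsilyloxy)-7-methylhexahydro-1H-isochromen-6(7H)-one
Conditions: MeI (10 equiv), [(Me2N)3S][Me3SiF2] (TASF, 1.0 equiv), THF, −78 to −30 °C
Reagents that add atoms: methyl iodide, CI
Why: Fluoride-induced regiospecific alkylation of an enol silane releases the C6=C7 enolate exactly where the cycloaddition stored it (the enol O–Si bond is far more fluoride-labile than the secondary C8 silyl ether), and methyl iodide attacks C7 on the convex face, anti to the pseudoaxial C8 silyloxy group and to ring B, which sets (7R) with the C7 and C8 oxygens cis.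

**Step 10**
Reactants: 14 methylated ketone
Product: 15 (3R,4aR,7R,8R,8aS)-8-(tert-butyldimethylsilyloxy)-7-hydroxy-3-(hydroxymethyl)-7-methylhexahydro-1H-isochromen-6(7H)-one
Conditions: H2 (1 atm), Pd(OH)2/C, EtOAc, rt
Reagents that add atoms: none
Why: Catalytic hydrogenolysis cleaves both benzyl ethers at the one stage of the route that contains no alkene, while ketone, cyclic ether and silyl ether are inert in ethyl acetate.

**Step 11**
Reactants: 15 keto diol
Product: 16 (3R,4aR,7R,8R,8aS)-8-(tert-butyldimethylsilyloxy)-7-hydroxy-7-methyl-6-oxooctahydro-1H-isochromene-3-carbaldehyde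
Conditions: Dess–Martin periodinane, CH2Cl2, 0 °C to rt
Reagents that add atoms: none
Why: Dess–Martin oxidation meets only one oxidisable hydroxyl, the primary C1' alcohol, because the C7 hydroxyl is tertiary, and any epimerisation at C3 is irrelevant since that centre is about to become sp2.

**Step 12**
Reactants: 16 keto aldehyde
Product: 17 (4aS,7R,8R,8aS)-8-(tert-butyldimethylsilyloxy)-7-methyl-6,7-bis(triethylsilyloxy)-3-[(triethylsilyloxy)methylidene]-3,4,4a,7,8,8a-hexahydro-1H-isochromene
Conditions: TESOTf (5 equiv), Et3N (8 equiv), CH2Cl2, 0 °C to rt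
Reagents that add atoms: triethylsilyl triflate, CC[Si](CC)(CC)OS(=O)(=O)C(F)(F)F
Why: Soft enolisation with a silyl triflate and amine is regiochemically unambiguous here, the ketone having hydrogens only at C5 (C7 is quaternary) and the aldehyde only at C3, and the same reagent caps the tertiary C7 hydroxyl, so that C8a–H is never exposed to base next to an enone.

**Step 13**
Reactants: 17 bis(enol silane)
Product: 18 (7R,8R,8aS)-8-(tert-butyldimethylsilyloxy)-7-methyl-6-oxo-7-(triethylsilyloxy)-6,7,8,8a-tetrahydro-1H-isochromene-3-carbaldehyde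
Conditions: Pd(OAc)2 (2.5 equiv), MeCN, rt to 40 °C
Reagents that add atoms: none
Why: Twofold Saegusa–Ito oxidation, in which each enol silane is turned by divalent palladium into an oxa-π-allyl complex that loses a syn β-hydrogen (H4a for the C5-bound metal on the convex face, one H4 for the C3-bound metal), creates C4a=C5 and C3=C4, erases the C3 and C4a stereocentres and leaves C7, C8 and C8a untouched.

**Step 14**
Reactants: 19 ethyl (S)-3-hydroxybutanoate
Product: 20 ethyl (2S,3S)-3-hydroxy-2-methylbutanoate
Conditions: LiN(i-Pr)2 (2.2 equiv), THF, −78 to −20 °C; MeI, DMPU, −78 to 0 °C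
Reagents that add atoms: methyl iodide, CI
Why: Fráter–Seebach alkylation: the chelated lithium alkoxide enolate is methylated on the face opposite the C3 methyl group, which gives the anti (2S,3S) product.

**Step 15**
Reactants: 20 ethyl (2S,3S)-3-hydroxy-2-methylbutanoate
Product: 21 ethyl (2S,3S)-3-(tert-butyldimethylsilyloxy)-2-methylbutanoate
Conditions: TBSCl, imidazole, DMF, rt
Reagents that add atoms: tert-butyldimethylsilyl chloride, CC(C)(C)[Si](C)(C)Cl
Why: Standard silylation of a secondary alcohol gives a group that survives hydride, ylide, phosphite and organolithium reagents and falls in the final fluoride step.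

**Step 16**
Reactants: 21 silyloxy ester
Product: 22 (2S,3S)-3-(tert-butyldimethylsilyloxy)-2-methylbutanal
Conditions: i-Bu2AlH (1.05 equiv), CH2Cl2, −78 °C
Reagents that add atoms: none
Why: Partial reduction of an ester by one equivalent of i-Bu2AlH at low temperature stops at the tetrahedral aluminium hemiacetal and delivers the α-chiral aldehyde without epimerisation.

**Step 17**
Reactants: 22 aldehyde
Product: 23 ethyl (2E,4R,5S)-5-(tert-butyldimethylsilyloxy)-2,4-dimethylhex-2-enoate
Conditions: Ph3P=C(CH3)CO2Et, toluene, 80 °C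
Reagents that add atoms: ethyl 2-(triphenylphosphoranylidene)propanoate, CCOC(=O)C(C)=P(c1ccccc1)(c1ccccc1)c1ccccc1
Why: Wittig olefination with a stabilised, α-branched ylide is reliably E-selective and, being free of added base, does not epimerise the α-stereocentre.

**Step 18**
Reactants: 23 enoate
Product: 24 (2E,4R,5S)-5-(tert-butyldimethylsilyloxy)-2,4-dimethylhex-2-en-1-ol
Conditions: i-Bu2AlH (2.3 equiv), CH2Cl2, −78 °C
Reagents that add atoms: none
Why: 1,2-Reduction of an enoate by i-Bu2AlH gives the allylic alcohol with the alkene geometry retained.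

**Step 19**
Reactants: 24 allylic alcohol
Product: 25 (2E,4R,5S)-1-bromo-5-(tert-butyldimethylsilyloxy)-2,4-dimethylhex-2-ene
Conditions: CBr4, PPh3, CH2Cl2, 0 °C
Reagents that add atoms: carbon tetrabromide, BrC(Br)(Br)Br
Why: Appel bromination converts the primary allylic alcohol under neutral conditions by SN2 displacement, without allylic transposition.

**Step 20**
Reactants: 25 allylic bromide
Product: 26 diethyl [(2E,4R,5S)-5-(tert-butyldimethylsilyloxy)-2,4-dimethylhex-2-en-1-yl]phosphonate
Conditions: P(OEt)3 (neat), 120 °C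
Reagents that add atoms: triethyl phosphite, CCOP(OCC)OCC
Why: Michaelis–Arbuzov reaction of a primary allylic bromide proceeds by SN2 attack of phosphorus at the CH2 terminus, keeping the E-trisubstituted alkene in place.

**Step 21**
Reactants: 18 dienone aldehyde; 26 allylic phosphonate
Product: 27 (7R,8R,8aS)-8-(tert-butyldimethylsilyloxy)-3-[(1E,3E,5R,6S)-6-(tert-butyldimethylsilyloxy)-3,5-dimethylhepta-1,3-dien-1-yl]-7-methyl-7-(triethylsilyloxy)-1,7,8,8a-tetrahydro-6H-isochromen-6-one
Conditions: 26, n-BuLi (0.95 equiv on 26), THF–DMPU, −78 °C; then 18, −78 to −20 °C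
Reagents that add atoms: none
Why: Horner–Wadsworth–Emmons olefination with a lithiated allylic phosphonate is E-selective for the new C1'=C2' bond, the aldehyde is far more electrophilic than the hindered, vinylogous-ester-type C6 ketone, and addition at −78 °C with no excess base should outrun deprotonation at C8a.

**Step 22**
Reactants: 27 protected deschloro compound
Product: 28 (7R,8R,8aS)-8-(tert-butyldimethylsilyloxy)-3-[(1E,3E,5R,6S)-6-(tert-butyldimethylsilyloxy)-3,5-dimethylhepta-1,3-dien-1-yl]-5-chloro-7-methyl-7-(triethylsilyloxy)-1,7,8,8a-tetrahydro-6H-isochromen-6-one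
Conditions: NCS (1.05 equiv), MeCN, 0 °C to rt, dark
Reagents that add atoms: N-chlorosuccinimide, O=C1CCC(=O)N1Cl
Why: Electrophilic halogenation of a doubly vinylogous ester: O2 pushes electron density through C3=C4–C4a=C5 onto C5, the α-carbon of the ketone and the site at which related isochromen-6-one chromophores take up halogen from N-halosuccinimides, whereas the side-chain diene is deactivated by conjugation to the carbonyl group, and loss of H5 restores the chromophore.

**Step 23**
Reactants: 28 protected chloro compound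
Product: 29 (7R,8R,8aS)-5-chloro-7,8-dihydroxy-3-[(1E,3E,5R,6S)-6-hydroxy-3,5-dimethylhepta-1,3-dien-1-yl]-7-methyl-1,7,8,8a-tetrahydro-6H-isochromen-6-one (CNP0536300.1)
Conditions: HF·pyridine, pyridine, THF, 0 °C to rt
Reagents that add atoms: none
Why: Buffered fluoride-mediated desilylation removes the three silyl ethers in one operation under weakly acidic conditions that avoid retro-aldol cleavage of the C7–C8 bond and vinylogous elimination of the C8 oxygen, both of which need base.

**Compound list**
1 | (R)-benzyl glycidyl ether | C(OCc1ccccc1)[C@H]1CO1 | starting material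
2 | (R)-1-(benzyloxy)pent-4-en-2-ol | O[C@@H](COCc1ccccc1)CC=C | intermediate
3 | acryloyl chloride | C=CC(=O)Cl | starting material
4 | (R)-1-(benzyloxy)pent-4-en-2-yl acrylate | C=CC(=O)O[C@@H](COCc1ccccc1)CC=C | intermediate
5 | (R)-6-(benzyloxymethyl)-5,6-dihydro-2H-pyran-2-one | O=C1O[C@@H](COCc2ccccc2)CC=C1 | intermediate
6 | 1-(benzyloxy)propan-2-one | CC(=O)COCc1ccccc1 | starting material
7 | sodium (Z)-2-(benzyloxy)-3-oxobut-1-en-1-olate | CC(=O)/C(OCc1ccccc1)=C/[O-].[Na+] | intermediate
8 | (Z)-3-(benzyloxy)-4-(tert-butyldimethylsilyloxy)but-3-en-2-one | CC(=O)/C(OCc1ccccc1)=C/O[Si](C)(C)C(C)(C)C | intermediate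
9 | (1Z)-2-(benzyloxy)-1,3-bis(tert-butyldimethylsilyloxy)buta-1,3-diene | C=C(O[Si](C)(C)C(C)(C)C)/C(OCc1ccccc1)=C/O[Si](C)(C)C(C)(C)C | intermediate
10 | (3R,4aR,8R,8aR) cis-fused cycloadduct lactone | O=C1O[C@@H](COCc3ccccc3)C[C@@H]2CC(O[Si](C)(C)C(C)(C)C)=C(OCc3ccccc3)[C@H](O[Si](C)(C)C(C)(C)C)[C@H]12 | intermediate
11 | ring-B-opened C1,C3-diol | OC[C@H]1[C@@H](O[Si](C)(C)C(C)(C)C)C(OCc2ccccc2)=C(O[Si](C)(C)C(C)(C)C)C[C@H]1C[C@@H](O)COCc1ccccc1 | intermediate
12 | C1 primary tosylate of 11 | Cc1ccc(cc1)S(=O)(=O)OC[C@H]1[C@@H](O[Si](C)(C)C(C)(C)C)C(OCc2ccccc2)=C(O[Si](C)(C)C(C)(C)C)C[C@H]1C[C@@H](O)COCc1ccccc1 | intermediate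
13 | (3R,4aR,8R,8aS) hexahydro-1H-isochromene enol silane | C1O[C@@H](COCc3ccccc3)C[C@@H]2CC(O[Si](C)(C)C(C)(C)C)=C(OCc3ccccc3)[C@H](O[Si](C)(C)C(C)(C)C)[C@H]12 | intermediate
14 | (3R,4aR,7R,8R,8aS) C7-methyl ketone | C1O[C@@H](COCc3ccccc3)C[C@@H]2CC(=O)[C@](C)(OCc3ccccc3)[C@H](O[Si](C)(C)C(C)(C)C)[C@H]12 | intermediate
15 | (3R,4aR,7R,8R,8aS) keto diol | C1O[C@@H](CO)C[C@@H]2CC(=O)[C@](C)(O)[C@H](O[Si](C)(C)C(C)(C)C)[C@H]12 | intermediate
16 | (3R,4aR,7R,8R,8aS) keto aldehyde | C1O[C@@H](C=O)C[C@@H]2CC(=O)[C@](C)(O)[C@H](O[Si](C)(C)C(C)(C)C)[C@H]12 | intermediate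
17 | (4aS,7R,8R,8aS) tris(triethylsilyl) bis(enol silane) | C1OC(=CO[Si](CC)(CC)CC)C[C@@H]2C=C(O[Si](CC)(CC)CC)[C@](C)(O[Si](CC)(CC)CC)[C@H](O[Si](C)(C)C(C)(C)C)[C@H]12 | intermediate
18 | (7R,8R,8aS) 6-oxo-tetrahydro-1H-isochromene-3-carbaldehyde | C1OC(C=O)=CC2=CC(=O)[C@](C)(O[Si](CC)(CC)CC)[C@H](O[Si](C)(C)C(C)(C)C)[C@H]12 | intermediate
19 | ethyl (S)-3-hydroxybutanoate | CCOC(=O)C[C@H](C)O | starting material
20 | ethyl (2S,3S)-3-hydroxy-2-methylbutanoate | CCOC(=O)[C@@H](C)[C@H](C)O | intermediate
21 | ethyl (2S,3S)-3-(tert-butyldimethylsilyloxy)-2-methylbutanoate | CCOC(=O)[C@@H](C)[C@H](C)O[Si](C)(C)C(C)(C)C | intermediate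
22 | (2S,3S)-3-(tert-butyldimethylsilyloxy)-2-methylbutanal | O=C[C@@H](C)[C@H](C)O[Si](C)(C)C(C)(C)C | intermediate
23 | ethyl (2E,4R,5S)-5-(tert-butyldimethylsilyloxy)-2,4-dimethylhex-2-enoate | CCOC(=O)/C(C)=C/[C@@H](C)[C@H](C)O[Si](C)(C)C(C)(C)C | intermediate
24 | (2E,4R,5S)-5-(tert-butyldimethylsilyloxy)-2,4-dimethylhex-2-en-1-ol | OC/C(C)=C/[C@@H](C)[C@H](C)O[Si](C)(C)C(C)(C)C | intermediate
25 | (2E,4R,5S)-1-bromo-5-(tert-butyldimethylsilyloxy)-2,4-dimethylhex-2-ene | BrC/C(C)=C/[C@@H](C)[C@H](C)O[Si](C)(C)C(C)(C)C | intermediate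
26 | diethyl [(2E,4R,5S)-5-(tert-butyldimethylsilyloxy)-2,4-dimethylhex-2-en-1-yl]phosphonate | CCOP(=O)(OCC)C/C(C)=C/[C@@H](C)[C@H](C)O[Si](C)(C)C(C)(C)C | intermediate
27 | protected deschloro compound | C1OC(/C=C/C(C)=C/[C@@H](C)[C@H](C)O[Si](C)(C)C(C)(C)C)=CC2=CC(=O)[C@](C)(O[Si](CC)(CC)CC)[C@H](O[Si](C)(C)C(C)(C)C)[C@H]12 | intermediate
28 | protected 5-chloro compound | C1OC(/C=C/C(C)=C/[C@@H](C)[C@H](C)O[Si](C)(C)C(C)(C)C)=CC2=C(Cl)C(=O)[C@](C)(O[Si](CC)(CC)CC)[C@H](O[Si](C)(C)C(C)(C)C)[C@H]12 | intermediate
29 | CNP0536300.1 | CC(/C=C/C1=CC2=C(Cl)C(=O)[C@](C)(O)[C@H](O)[C@@H]2CO1)=C\[C@@H](C)[C@H](C)O | target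

**Step count and weak points**
Total: 23 steps. Longest linear sequence: 14 steps from 1 (steps 1–3, 6–13, 21–23).

**Step 6.** The unactivated lactone may be too poor a partner for a crowded, trisubstituted diene. Slow conversion, diene decomposition under prolonged pressure, or erosion of endo and facial selectivity could then become limiting.

**Step 9.** The metal-free enolate may expel the C8 silyloxy group (E1cB) or be methylated on oxygen, or fluoride may attack the C8 silyl ether.
- The fallback sets out from 13 and returns at 14, and it never generates an enolate.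
- The neutral enol silane is alkylated by the thionium ion from chloromethyl phenyl sulfide (PhSCH2Cl, catalytic ZnBr2, CH2Cl2, 0 °C to rt), again on the convex face, to give the 7-(phenylsulfanylmethyl) ketone F1.
- Desulfurisation by acetone-deactivated Raney Ni in EtOH turns CH2SPh into the C7 methyl group of 14 while sparing the benzyl ethers.

**Step 13.** Acetic acid released in the first oxidation may protodesilylate the remaining enol silane. Alternatively, the hindered, oxygen-bearing C3 palladium enolate may be slow to eliminate, so that the reaction stalls after one dehydrogenation.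
- The fallback sets out from 17 and returns at 18, and it replaces palladium chemistry by selenoxide elimination.
- PhSeCl (2.1 equiv, CH2Cl2, −78 °C) selenenylates both enol silanes on the convex face to give the 3,5-bis(phenylselanyl) keto aldehyde F2.
- Oxidation (H2O2, pyridine, CH2Cl2, 0 °C) triggers two syn eliminations, toward H4a (cis to the C5 selenium) and toward C4, giving 18.

**Further compounds**
F1 | step 9 | analogue of 14 carrying CH2SPh in place of the C7 methyl group | C1O[C@@H](COCc3ccccc3)C[C@@H]2CC(=O)[C@](CSc3ccccc3)(OCc3ccccc3)[C@H](O[Si](C)(C)C(C)(C)C)[C@H]12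
F2 | step 13 | 3,5-bis(phenylselanyl) keto aldehyde (both selenium atoms cis to H4a and H8a; O7 as TES ether, O8 as TBS ether) | C1O[C@@](C=O)([Se]c3ccccc3)C[C@@H]2[C@@H]([Se]c3ccccc3)C(=O)[C@](C)(O[Si](CC)(CC)CC)[C@H](O[Si](C)(C)C(C)(C)C)[C@H]12
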